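**Retrosynthetic overview**
1. Target 19 ← silyl ether 18 by desilylation. Both indole rings are bought; the γ-lactone is the only ring made and is made last.
2. 18 ← bromo enol ester 15 by closing the lactone between C4 (the ring CH2) and C5 (the oxygen-bearing CH): a 5-exo-trig radical cyclisation through the ester.
3. Enabling feature: lactone C5 carries the ring oxygen O1 and a CH2 that sits on C3 of the 2,3-disubstituted indole. C5 and that CH2 can therefore be an indole-conjugated (Z)-enol ester; attack at C5 leaves a stabilised indol-3-ylmethyl radical, and the C3 oxygen stereocentre (from methyl (R)-glycidate) steers C5 trans.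
4. 15 ← Ru-catalysed anti-Markovnikov addition of acid 14 (three steps from methyl (R)-glycidate) to the 3-ethynyl-2,3'-diindolylmethane 9.
5. 9 ← C3 iodination and Sonogashira coupling of 5 ← C2-lithiated 1-methylindole + 1-methylindole-3-carbaldehyde, then deoxygenation.

Key step: step 10

Remark: the target is the (3R,5R) lactone, i.e. 3-OH and the 5-(indolylmethyl) group are trans. Lactone atoms are numbered O1, C2 (C=O), C3 (CH–O), C4 (CH2), C5 (CH–O1). The descriptor of the glycidate-derived carbon changes (R in 10, S in 11–15, R in 18–19) only through CIP priorities; no bond at that carbon is touched.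

Step 1
Reactants: 1 1-methyl-1H-indole; 2 1-methyl-1H-indole-3-carbaldehyde
Product: 4 (1-methyl-1H-indol-2-yl)(1-methyl-1H-indol-3-yl)methanol (racemic), via 2-lithio-1-methylindole 3 (not isolated)
Conditions: n-BuLi, THF, 0 °C → rt; then 2, −78 °C → rt; H2O
Reagents that add atoms: none
Why: C2-lithiation of N-methylindole and 1,2-addition of the aryllithium to the aldehyde; the carbinol stereocentre is removed in step 2, so the racemate is used.

Step 2
Reactants: 4 (1-methyl-1H-indol-2-yl)(1-methyl-1H-indol-3-yl)methanol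
Product: 5 1-methyl-2-[(1-methyl-1H-indol-3-yl)methyl]-1H-indole
Conditions: LiAlH4, AlCl3, Et2O/THF, 0 °C → rt; aqueous work-up
Reagents that add atoms: none
Why: Mixed-hydride (chloroalane) deoxygenation of a diheteroaryl carbinol, in which the indole-stabilised cation is captured by hydride faster than by the nucleophilic C3 of the product and the indole rings are not reduced.

Step 3
Reactants: 5 1-methyl-2-[(1-methyl-1H-indol-3-yl)methyl]-1H-indole
Product: 6 3-iodo-1-methyl-2-[(1-methyl-1H-indol-3-yl)methyl]-1H-indole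
Conditions: NIS (1.0 equiv), DMF, −20 → 0 °C, dark
Reagents that add atoms: N-iodosuccinimide, O=C1CCC(=O)N1I
Why: Electrophilic aromatic iodination at C3 of the 2-alkyl-1-methylindole, the most nucleophilic position of 5, since the other indole has only its less reactive C2 free.

Step 4
Reactants: 6 3-iodo-1-methyl-2-[(1-methyl-1H-indol-3-yl)methyl]-1H-indole; 7 ethynyltrimethylsilane
Product: 8 1-methyl-2-[(1-methyl-1H-indol-3-yl)methyl]-3-[(trimethylsilyl)ethynyl]-1H-indole
Conditions: Pd(PPh3)2Cl2 (cat.), CuI (cat.), Et3N, THF, rt → 40 °C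
Reagents that add atoms: none
Why: Sonogashira coupling of a 3-iodoindole with a terminal alkyne under mild, acid-free conditions.

Step 5
Reactants: 8 1-methyl-2-[(1-methyl-1H-indol-3-yl)methyl]-3-[(trimethylsilyl)ethynyl]-1H-indole
Product: 9 3-ethynyl-1-methyl-2-[(1-methyl-1H-indol-3-yl)methyl]-1H-indole
Conditions: K2CO3 (cat.), MeOH/THF, rt
Reagents that add atoms: none
Why: Base-catalysed methanolysis of the alkynyl C–Si bond (protiodesilylation), which leaves the rest of the molecule untouched.

Step 6
Reactants: 10 methyl (R)-oxirane-2-carboxylate (methyl (R)-glycidate)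
Product: 11 methyl (S)-3-bromo-2-hydroxypropanoate
Conditions: LiBr, AcOH, THF, 0 °C → rt
Reagents that add atoms: lithium bromide, [Li+].[Br-]
Why: Acid-assisted SN2 opening of the glycidic ester by bromide at the unsubstituted C3 (halohydrin formation), which does not touch the C2–O bond, so the stereocentre is retained.

Step 7
Reactants: 11 methyl (S)-3-bromo-2-hydroxypropanoate
Product: 12 methyl (S)-3-bromo-2-[(tert-butyldimethylsilyl)oxy]propanoate
Conditions: TBSOTf, 2,6-lutidine, CH2Cl2, −78 → 0 °C
Reagents that add atoms: tert-butyldimethylsilyl trifluoromethanesulfonate, CC(C)(C)[Si](C)(C)OS(=O)(=O)C(F)(F)F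
Why: Silylation of the secondary alcohol with a silyl triflate and a hindered, non-nucleophilic base that does not displace or eliminate the bromide.

Step 8
Reactants: 12 methyl (S)-3-bromo-2-[(tert-butyldimethylsilyl)oxy]propanoate
Product: 14 (S)-3-bromo-2-[(tert-butyldimethylsilyl)oxy]propanoic acid, via trimethylstannyl ester 13 (not isolated)
Conditions: Me3SnOH, 1,2-dichloroethane, 70 °C; then 1 M HCl
Reagents that add atoms: trimethyltin hydroxide, C[Sn](C)(C)O
Why: Trimethyltin hydroxide cleaves the methyl ester under neutral conditions via the stannyl ester, avoiding the aqueous base under which a β-bromo ester would lose HBr or epimerise.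

Step 9
Reactants: 9 3-ethynyl-1-methyl-2-[(1-methyl-1H-indol-3-yl)methyl]-1H-indole; 14 (S)-3-bromo-2-[(tert-butyldimethylsilyl)oxy]propanoic acid
Product: 15 (Z)-2-{1-methyl-2-[(1-methyl-1H-indol-3-yl)methyl]-1H-indol-3-yl}ethenyl (2S)-3-bromo-2-[(tert-butyldimethylsilyl)oxy]propanoate
Conditions: Ru(2-methylallyl)2(dppb) (cat.), toluene, 60 °C, argon
Reagents that add atoms: none
Why: Ruthenium-catalysed anti-Markovnikov addition of a carboxylic acid to a terminal alkyne via a ruthenium vinylidene, which gives the (Z)-enol ester under base-free conditions that spare the primary bromide and the silyl ether.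

Step 10
Reactants: 15 (Z)-2-{1-methyl-2-[(1-methyl-1H-indol-3-yl)methyl]-1H-indol-3-yl}ethenyl (2S)-3-bromo-2-[(tert-butyldimethylsilyl)oxy]propanoate
Product: 18 (3R,5R)-3-[(tert-butyldimethylsilyl)oxy]-5-({1-methyl-2-[(1-methyl-1H-indol-3-yl)methyl]-1H-indol-3-yl}methyl)dihydrofuran-2(3H)-one, via primary alkyl radical 16 (not isolated), via indolylmethyl radical 17 (not isolated)
Conditions: Bu3SnH (1.3 equiv, syringe pump over 8 h), AIBN (cat., in portions), degassed benzene (5 mM), 80 °C; KF work-up
Reagents that add atoms: none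
Why: Proposed new method: Bu3Sn• abstracts bromine from 15 to give the primary radical 16 at lactone C4, which adds 5-exo-trig to the oxygen-bearing alkene carbon C5 of the enol ester through the s-trans rotamer of the ester, closing the γ-lactone and leaving the indol-3-ylmethyl radical 17, which takes a hydrogen atom from Bu3SnH. The closest known reaction types are tin-hydride 5-exo-trig cyclisations of ester- and haloacetal-tethered alkyl radicals (Ueno–Stork) and the β-alkoxyacrylate cyclisation, in which an alkyl radical attacks the oxygen-bearing alkene carbon; new here is the enol ester as acceptor with the ester itself as tether. The step needs 5-exo over 6-endo closure and cyclisation over premature reduction: the indolyl group on the distal alkene carbon makes 17 a stabilised benzylic radical, and the low stannane concentration at 80 °C gives 16 time to reach the reactive ester rotamer. The new stereocentre C5 is controlled by the existing C3 centre: in the chair-like Beckwith–Houk transition state the bulky OTBS group next to the radical carbon sits pseudo-equatorial, which for a 2-substituted hexenyl-type radical is expected to place the new C5 substituent trans, i.e. (3R,5R). The alkene geometry is not carried into the product because the radical carbon becomes a CH2 group.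

Step 11
Reactants: 18 (3R,5R)-3-[(tert-butyldimethylsilyl)oxy]-5-({1-methyl-2-[(1-methyl-1H-indol-3-yl)methyl]-1H-indol-3-yl}methyl)dihydrofuran-2(3H)-one
Product: 19 chaetoindolone C, (3R,5R)-3-hydroxy-5-({1-methyl-2-[(1-methyl-1H-indol-3-yl)methyl]-1H-indol-3-yl}methyl)dihydrofuran-2(3H)-one
Conditions: HF·pyridine, pyridine, THF, 0 °C → rt
Reagents that add atoms: none
Why: Fluoride cleavage of the secondary TBS ether with buffered HF·pyridine, which avoids the basic conditions that could epimerise C3 or open the lactone.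

**Compound list**
1 | 1-methyl-1H-indole | Cn1ccc2ccccc21 | starting material
2 | 1-methyl-1H-indole-3-carbaldehyde | Cn1cc(C=O)c2ccccc21 | starting material
3 | 2-lithio-1-methyl-1H-indole | [Li]c1cc2ccccc2n1C | intermediate (not isolated)
4 | (1-methyl-1H-indol-2-yl)(1-methyl-1H-indol-3-yl)methanol, racemic | Cn1cc(C(O)c2cc3ccccc3n2C)c2ccccc21 | intermediate
5 | 1-methyl-2-[(1-methyl-1H-indol-3-yl)methyl]-1H-indole | Cn1cc(Cc2cc3ccccc3n2C)c2ccccc21 | intermediate
6 | 3-iodo-1-methyl-2-[(1-methyl-1H-indol-3-yl)methyl]-1H-indole | Cn1cc(Cc2c(I)c3ccccc3n2C)c2ccccc21 | intermediate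
7 | ethynyltrimethylsilane | C#C[Si](C)(C)C | starting material
8 | 1-methyl-2-[(1-methyl-1H-indol-3-yl)methyl]-3-[(trimethylsilyl)ethynyl]-1H-indole | Cn1cc(Cc2c(C#C[Si](C)(C)C)c3ccccc3n2C)c2ccccc21 | intermediate
9 | 3-ethynyl-1-methyl-2-[(1-methyl-1H-indol-3-yl)methyl]-1H-indole | Cn1cc(Cc2c(C#C)c3ccccc3n2C)c2ccccc21 | intermediate
10 | methyl (R)-oxirane-2-carboxylate | COC(=O)[C@H]1CO1 | starting material
11 | methyl (S)-3-bromo-2-hydroxypropanoate | COC(=O)[C@H](O)CBr | intermediate
12 | methyl (S)-3-bromo-2-[(tert-butyldimethylsilyl)oxy]propanoate | COC(=O)[C@H](O[Si](C)(C)C(C)(C)C)CBr | intermediate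
13 | trimethylstannyl (S)-3-bromo-2-[(tert-butyldimethylsilyl)oxy]propanoate | C[Sn](C)(C)OC(=O)[C@H](O[Si](C)(C)C(C)(C)C)CBr | intermediate (not isolated)
14 | (S)-3-bromo-2-[(tert-butyldimethylsilyl)oxy]propanoic acid | OC(=O)[C@H](O[Si](C)(C)C(C)(C)C)CBr | intermediate
15 | (Z)-2-{1-methyl-2-[(1-methyl-1H-indol-3-yl)methyl]-1H-indol-3-yl}ethenyl (2S)-3-bromo-2-[(tert-butyldimethylsilyl)oxy]propanoate | Cn1cc(Cc2c(/C=C\OC(=O)[C@H](O[Si](C)(C)C(C)(C)C)CBr)c3ccccc3n2C)c2ccccc21 | intermediate
16 | primary radical at C4 (15 with the bromine replaced by an unpaired electron) | Cn1cc(Cc2c(/C=C\OC(=O)[C@H](O[Si](C)(C)C(C)(C)C)[CH2])c3ccccc3n2C)c2ccccc21 | intermediate (not isolated)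
17 | cyclised (3R,5R)-lactone with the radical on the carbon between C5 and indole C3 | Cn1cc(Cc2c([CH][C@@H]3C[C@@H](O[Si](C)(C)C(C)(C)C)C(=O)O3)c3ccccc3n2C)c2ccccc21 | intermediate (not isolated)
18 | (3R,5R)-3-[(tert-butyldimethylsilyl)oxy]-5-({1-methyl-2-[(1-methyl-1H-indol-3-yl)methyl]-1H-indol-3-yl}methyl)dihydrofuran-2(3H)-one | Cn1cc(Cc2c(C[C@@H]3C[C@@H](O[Si](C)(C)C(C)(C)C)C(=O)O3)c3ccccc3n2C)c2ccccc21 | intermediate
19 | chaetoindolone C, (3R,5R)-3-hydroxy-5-({1-methyl-2-[(1-methyl-1H-indol-3-yl)methyl]-1H-indol-3-yl}methyl)dihydrofuran-2(3H)-one | Cn1cc(Cc2c(C[C@@H]3C[C@@H](O)C(=O)O3)c3ccccc3n2C)c2ccccc21 | target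

**Step count**
Total: 11 steps. Longest linear sequence: 8 steps (1–5, 9–11); acid 14 is made in 3 steps (6–8) and joins at step 9.

**Steps most likely to fail**

Step 10 (Proposed new method). The radical may be reduced before the ester has rotated into the reactive rotamer, and the facial selectivity at C5 under control of the C3 silyloxy group may be low. The fallback uses known chemistry, sets out from 6 and returns at 19. Iodine–magnesium exchange of 6 (i-PrMgCl·LiCl, THF, −20 °C) gives {1-methyl-2-[(1-methyl-1H-indol-3-yl)methyl]-1H-indol-3-yl}magnesium chloride F1. F1 displaces the tosylate of commercial (S)-5-(tosyloxymethyl)dihydrofuran-2(3H)-one (Cc1ccc(cc1)S(=O)(=O)OC[C@@H]1CCC(=O)O1, from L-glutamic acid) under copper catalysis (CuI, THF, −30 → 0 °C). This gives (S)-5-({1-methyl-2-[(1-methyl-1H-indol-3-yl)methyl]-1H-indol-3-yl}methyl)dihydrofuran-2(3H)-one F2, with C5 taken from the chiral pool. Deprotonation (LiHMDS, THF, −78 °C) and oxidation of the lactone enolate with 2-(phenylsulfonyl)-3-phenyloxaziridine, which enters anti to the C5 substituent, should give 19 directly.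

Step 9. The vinylidene pathway may stall on the electron-rich, ortho-substituted heteroaryl alkyne or give the wrong regio- or stereoisomer, and the β-bromo acid may lactonise or eliminate on heating. The fallback sets out from 9 and returns at 18. Hydroboration of 9 with pinacolborane (Cp2Zr(H)Cl cat., CH2Cl2, rt) gives the (E)-alkenyl pinacolboronate F3. KHF2 (MeOH/H2O) converts it into the potassium (E)-alkenyltrifluoroborate F4. Copper-catalysed oxidative C–O coupling of F4 with acid 14 (Cu(OAc)2, DMAP, 4 Å molecular sieves, O2, CH2Cl2, rt) gives the (E)-enol ester F5. Under the conditions of step 10, F5 converges on radical 17 and hence on 18, because the alkene geometry is lost at the radical stage.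

Step 8. Ester cleavage next to the bromide may cause loss of HBr, bromide displacement or β-lactone formation from the bromo carboxylate. The fallback sets out from 10 and returns at 14. The epoxy ester is saponified first (KOH, EtOH, 0 °C) to potassium (R)-oxirane-2-carboxylate F6. The epoxide is then opened with 48% aqueous HBr (0 °C) to (S)-3-bromo-2-hydroxypropanoic acid F7. Both oxygens are silylated (TBSCl, imidazole, DMF) to tert-butyldimethylsilyl (S)-3-bromo-2-[(tert-butyldimethylsilyl)oxy]propanoate F8, and only the silyl ester is cleaved (AcOH/THF/H2O, rt) to give 14, so no ester hydrolysis is needed in the presence of the bromide.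

**Further compounds**
F1 | step 10 | {1-methyl-2-[(1-methyl-1H-indol-3-yl)methyl]-1H-indol-3-yl}magnesium chloride | Cl[Mg]c1c(Cc2cn(C)c3ccccc23)n(C)c2ccccc12
F2 | step 10 | (S)-5-({1-methyl-2-[(1-methyl-1H-indol-3-yl)methyl]-1H-indol-3-yl}methyl)dihydrofuran-2(3H)-one | Cn1cc(Cc2c(C[C@@H]3CCC(=O)O3)c3ccccc3n2C)c2ccccc21
F3 | step 9 | (E)-1-methyl-2-[(1-methyl-1H-indol-3-yl)methyl]-3-[2-(4,4,5,5-tetramethyl-1,3,2-dioxaborolan-2-yl)ethenyl]-1H-indole | Cn1cc(Cc2c(/C=C/B3OC(C)(C)C(C)(C)O3)c3ccccc3n2C)c2ccccc21
F4 | step 9 | potassium (E)-trifluoro(2-{1-methyl-2-[(1-methyl-1H-indol-3-yl)methyl]-1H-indol-3-yl}ethenyl)borate | [K+].Cn1cc(Cc2c(/C=C/[B-](F)(F)F)c3ccccc3n2C)c2ccccc21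
F5 | step 9 | (E)-2-{1-methyl-2-[(1-methyl-1H-indol-3-yl)methyl]-1H-indol-3-yl}ethenyl (2S)-3-bromo-2-[(tert-butyldimethylsilyl)oxy]propanoate | Cn1cc(Cc2c(/C=C/OC(=O)[C@H](O[Si](C)(C)C(C)(C)C)CBr)c3ccccc3n2C)c2ccccc21
F6 | step 8 | potassium (R)-oxirane-2-carboxylate | [K+].[O-]C(=O)[C@H]1CO1
F7 | step 8 | (S)-3-bromo-2-hydroxypropanoic acid | OC(=O)[C@H](O)CBr
F8 | step 8 | tert-butyldimethylsilyl (S)-3-bromo-2-[(tert-butyldimethylsilyl)oxy]propanoate | CC(C)(C)[Si](C)(C)OC(=O)[C@H](O[Si](C)(C)C(C)(C)C)CBr
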